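The plan closes ring B (C5–C10, drimane numbering) last, by making the C9–C10 bond in a cation–olefin cyclization. Acid protonates the C1=C10 alkene of an (S)-α-cyclogeranyl ring A; the tertiary C10 cation is captured by C9 of a tethered (E)-enoate, and loss of H7 leaves the C7=C8 alkene. One operation gives ring B, the quaternary methyl-bearing C10 with the trans ring fusion, and the trisubstituted alkene, all relayed from the purchased C5 centre and the C6 carbinol. It exploits the head-to-tail isoprenoid pattern of ring B, in which the methyl-bearing carbons C8 and C10 flank C9. The precursor is an open-chain δ-silyloxy-β-methyl enoate on ring A. C9 is hydroxylated afterwards through the aldehyde dienolate.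

Key step: step 4

Assumption: (S)-(−)-α-ionone is bought as the single enantiomer; trimethyl phosphonoacetate, (2E,4E,6E)-octa-2,4,6-trienoic acid and all reagents are catalogue chemicals.

Numbering: drimane numbering is used for all compounds (ring A = C1–C5 and C10, ring B = C5–C10, C11 = formyl carbon on C9, C12 = methyl on C8); in the open-chain precursors each atom carries the number it has in the target.

Step 1
Reactants: 1 (S)-α-ionone
Product: 3 (4S)-4-hydroxy-4-[(1S)-2,6,6-trimethylcyclohex-2-en-1-yl]butan-2-one, via β-boryl ketone 2 (not isolated)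
Conditions: CuCl (5 mol %), NaOtBu (10 mol %), Josiphos-type ligand 1-[2-(diphenylphosphino)ferrocenyl]ethyldicyclohexylphosphine (6 mol %, enantiomer giving 6S), B2pin2 (1.2 equiv), MeOH (2 equiv), THF, rt; then NaBO3·4H2O, THF/H2O, rt
Reagents that add atoms: bis(pinacolato)diboron, CC1(C)OB(OC1(C)C)B1OC(C)(C)C(C)(C)O1 (boron of intermediate 2 only); sodium perborate, [Na+].[O-]OB=O (oxygen at C6 of 3)
Why: Copper-catalysed conjugate borylation of the enone (β-boration) should place boron at C6 under control of the chiral ligand, whose enantiomer is chosen so that the 6S boronate forms next to the purchased C5 centre, and perborate oxidation exchanges boron for oxygen with retention.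

Step 2
Reactants: 3 (4S)-4-hydroxy-4-[(1S)-2,6,6-trimethylcyclohex-2-en-1-yl]butan-2-one
Product: 4 (4S)-4-(triethylsilyloxy)-4-[(1S)-2,6,6-trimethylcyclohex-2-en-1-yl]butan-2-one
Conditions: Et3SiOTf (1.3 equiv), 2,6-lutidine (2 equiv), CH2Cl2, −78 °C
Reagents that add atoms: triethylsilyl trifluoromethanesulfonate, CC[Si](CC)(CC)OS(=O)(=O)C(F)(F)F
Why: Silyl ether formation on the secondary alcohol should proceed cleanly with the silyl triflate and masks the β-hydroxy ketone against retro-aldol cleavage in the basic olefination that follows; no stereocentre is touched.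

Step 3
Reactants: 4 (4S)-4-(triethylsilyloxy)-4-[(1S)-2,6,6-trimethylcyclohex-2-en-1-yl]butan-2-one; 5 trimethyl phosphonoacetate
Product: 6 methyl (2E,5S)-3-methyl-5-(triethylsilyloxy)-5-[(1S)-2,6,6-trimethylcyclohex-2-en-1-yl]pent-2-enoate
Conditions: NaH (3 equiv), 5 (3 equiv), THF, 0 → 45 °C; E isomer separated by chromatography
Reagents that add atoms: none
Why: Horner–Wadsworth–Emmons olefination of the methyl ketone should give the trisubstituted enoate mainly as the E isomer (the Z isomer is removed), which adds C9 and C11 and creates the nucleophilic alkene for ring closure.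

Step 4
Reactants: 6 methyl (2E,5S)-3-methyl-5-(triethylsilyloxy)-5-[(1S)-2,6,6-trimethylcyclohex-2-en-1-yl]pent-2-enoate
Product: 8 methyl (5S,6S,9S,10S)-6-hydroxydrim-7-en-11-oate (6α-OH and 5α-H and 9α-H with 10β-methyl and 9β-ester), via cyclized triethylsilyl ether 7 (not isolated)
Conditions: SnCl4 (2 equiv), CF3CO2H (1 equiv), CH2Cl2, −78 → −40 °C; aq. NaHCO3; then pyridinium p-toluenesulfonate, MeOH, rt on the crude product
Reagents that add atoms: none
Why: The Lewis acid-assisted Brønsted acid SnCl4–CF3CO2H protonates C1 of the ring alkene, the tertiary C10 cation is attacked by C9 (the α-carbon of the enoate), and the tertiary C8 cation so formed loses H7 to give the C7=C8 alkene; mild acidic methanolysis then frees the C6 hydroxyl group. The closest known reaction type is the acid-mediated cation–olefin cyclization of monocyclofarnesic esters to bicyclofarnesic (drim-7-en-11-oic) esters. Ring B closes by C9–C10 bond formation in a 6-endo-trig mode through a chair-like transition state. C10 is controlled by the C5 stereocentre: the C6 chain stays equatorial on ring A and C9 adds to the face of the cation syn to the axial C5–H, which gives the trans ring fusion with the β-methyl group, while C9 follows from the E geometry of the enoate (ester equatorial) and is re-set in step 7 in any case. The step needs attack through C9 and not C8, trans fusion and endocyclic proton loss; the polarity of the enoate (positive charge develops only at the tertiary β-carbon C8), the equatorial place of the 6S oxygen in the trans chair, and the axial H7 secure these, and a conjugated C8=C9 isomer would feed the same dienolate in step 7.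

Step 5
Reactants: 8 methyl (5S,6S,9S,10S)-6-hydroxydrim-7-en-11-oate
Product: 9 (5S,6S,9S,10R)-drim-7-ene-6α,11-diol
Conditions: LiAlH4 (2 equiv), THF, 0 °C → rt
Reagents that add atoms: none
Why: Hydride reduction of the methyl ester (LiAlH4 reduction) should give the primary alcohol at C11 without touching the stereocentres or the trisubstituted alkene.

Step 6
Reactants: 9 (5S,6S,9S,10R)-drim-7-ene-6α,11-diol
Product: 10 (5S,6S,9S,10S)-6α-hydroxydrim-7-en-11-al
Conditions: TEMPO (10 mol %), PhI(OAc)2 (1.1 equiv), CH2Cl2, rt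
Reagents that add atoms: none
Why: The oxoammonium species derived from TEMPO oxidizes the less hindered primary C11 alcohol much faster than the hindered secondary allylic C6 alcohol (chemoselective alcohol oxidation), so the β,γ-unsaturated aldehyde should result without over-oxidation.

Step 7
Reactants: 10 (5S,6S,9S,10S)-6α-hydroxydrim-7-en-11-al
Product: 12 (5S,6S,9R,10S)-6α,9α-dihydroxydrim-7-en-11-al, via dipotassium alkoxide dienolate 11 (not isolated)
Conditions: KN(SiMe3)2 (2.3 equiv), THF, −78 °C; then 2-(phenylsulfonyl)-3-phenyloxaziridine (1.3 equiv), −78 °C; aq. NH4Cl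
Reagents that add atoms: 2-(phenylsulfonyl)-3-phenyloxaziridine, O=S(=O)(c1ccccc1)N1OC1c1ccccc1
Why: Two equivalents of base give the C6 alkoxide and the extended dienolate O–C11=C9–C8=C7, and electrophilic oxygen transfer from the N-sulfonyloxaziridine (enolate α-hydroxylation) should occur at C9 from the α face, opposite the axial C10 methyl group, which sets the 9α-hydroxyl group and leaves the C7=C8 alkene in place.

Step 8
Reactants: 12 (5S,6S,9R,10S)-6α,9α-dihydroxydrim-7-en-11-al; 13 (2E,4E,6E)-octa-2,4,6-trienoic acid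
Product: 15 (1S,4R,4aS,8aS)-4-formyl-4-hydroxy-3,4a,8,8-tetramethyl-1,4,4a,5,6,7,8,8a-octahydronaphthalen-1-yl (2E,4E,6E)-octa-2,4,6-trienoate (target), via mixed anhydride 14 (not isolated)
Conditions: 13 (1.5 equiv), 2,4,6-trichlorobenzoyl chloride (1.5 equiv), Et3N (3 equiv), THF, rt; then 12, DMAP, toluene, rt
Reagents that add atoms: 2,4,6-trichlorobenzoyl chloride, O=C(Cl)c1c(Cl)cc(Cl)cc1Cl (aroyl group of intermediate 14 only)
Why: Yamaguchi esterification through the mixed anhydride should acylate only the secondary C6 hydroxyl group, because the tertiary C9 hydroxyl group is too hindered, and the mild conditions should preserve the all-E triene and the α-hydroxy aldehyde.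

Compound list

1 | (S)-α-ionone, (3E)-4-[(1S)-2,6,6-trimethylcyclohex-2-en-1-yl]but-3-en-2-one | CC(=O)/C=C/[C@@H]1C(C)=CCCC1(C)C | starting material
2 | (4S)-4-(4,4,5,5-tetramethyl-1,3,2-dioxaborolan-2-yl)-4-[(1S)-2,6,6-trimethylcyclohex-2-en-1-yl]butan-2-one | CC(=O)C[C@H](B2OC(C)(C)C(C)(C)O2)[C@@H]1C(C)=CCCC1(C)C | intermediate (not isolated)
3 | (4S)-4-hydroxy-4-[(1S)-2,6,6-trimethylcyclohex-2-en-1-yl]butan-2-one | CC(=O)C[C@H](O)[C@@H]1C(C)=CCCC1(C)C | intermediate
4 | (4S)-4-(triethylsilyloxy)-4-[(1S)-2,6,6-trimethylcyclohex-2-en-1-yl]butan-2-one | CC(=O)C[C@H](O[Si](CC)(CC)CC)[C@@H]1C(C)=CCCC1(C)C | intermediate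
5 | trimethyl phosphonoacetate, methyl 2-(dimethoxyphosphoryl)acetate | COC(=O)CP(=O)(OC)OC | starting material
6 | methyl (2E,5S)-3-methyl-5-(triethylsilyloxy)-5-[(1S)-2,6,6-trimethylcyclohex-2-en-1-yl]pent-2-enoate | COC(=O)/C=C(\C)C[C@H](O[Si](CC)(CC)CC)[C@@H]1C(C)=CCCC1(C)C | intermediate
7 | methyl (5S,6S,9S,10S)-6α-(triethylsilyloxy)drim-7-en-11-oate (trans-fused; 9α-H) | CC[Si](CC)(CC)O[C@H]1C=C(C)[C@H](C(=O)OC)[C@@]2(C)CCCC(C)(C)[C@H]12 | intermediate (not isolated)
8 | methyl (5S,6S,9S,10S)-6α-hydroxydrim-7-en-11-oate, methyl (1S,4S,4aS,8aS)-4-hydroxy-2,5,5,8a-tetramethyl-1,4,4a,5,6,7,8,8a-octahydronaphthalene-1-carboxylate | O[C@H]1C=C(C)[C@H](C(=O)OC)[C@@]2(C)CCCC(C)(C)[C@H]12 | intermediate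
9 | (5S,6S,9S,10R)-drim-7-ene-6α,11-diol (same spatial arrangement as 8; the descriptor at C10 changes by priority only) | O[C@H]1C=C(C)[C@H](CO)[C@@]2(C)CCCC(C)(C)[C@H]12 | intermediate
10 | (5S,6S,9S,10S)-6α-hydroxydrim-7-en-11-al | O[C@H]1C=C(C)[C@H](C=O)[C@@]2(C)CCCC(C)(C)[C@H]12 | intermediate
11 | dipotassium salt of 10 (C6 alkoxide and C11=C9–C8=C7 dienolate) | [K+].[K+].[O-][C@H]1C=C(C)C(=C[O-])[C@@]2(C)CCCC(C)(C)[C@H]12 | intermediate (not isolated)
12 | (5S,6S,9R,10S)-6α,9α-dihydroxydrim-7-en-11-al, (1R,4S,4aS,8aS)-1,4-dihydroxy-2,5,5,8a-tetramethyl-1,4,4a,5,6,7,8,8a-octahydronaphthalene-1-carbaldehyde | O[C@H]1C=C(C)[C@](O)(C=O)[C@@]2(C)CCCC(C)(C)[C@H]12 | intermediate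
13 | (2E,4E,6E)-octa-2,4,6-trienoic acid | C/C=C/C=C/C=C/C(=O)O | starting material
14 | (2E,4E,6E)-octa-2,4,6-trienoic 2,4,6-trichlorobenzoic anhydride | C/C=C/C=C/C=C/C(=O)OC(=O)c1c(Cl)cc(Cl)cc1Cl | intermediate (not isolated)
15 | (1S,4R,4aS,8aS)-4-formyl-4-hydroxy-3,4a,8,8-tetramethyl-1,4,4a,5,6,7,8,8a-octahydronaphthalen-1-yl (2E,4E,6E)-octa-2,4,6-trienoate, 6α-[(2E,4E,6E)-octa-2,4,6-trienoyloxy]-9α-hydroxydrim-7-en-11-al | C/C=C/C=C/C=C/C(=O)O[C@H]1C=C(C)[C@](O)(C=O)[C@@]2(C)CCCC(C)(C)[C@H]12 | target

Total step count: 8. Longest linear sequence: 8 steps (1 → 15).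

Steps most likely to fail

Step 4 (key step). Capture of the C10 cation by the electron-poor enoate may be slower than proton loss to the tetrasubstituted C5=C10 alkene. That would erase the C5 centre and make the C6–O bond allylic and prone to ionization; the new allylic C6–O bond of the product may also ionize under the Lewis acid. The fallback sets out from 6 and comes back at 9. It first turns the enoate into a more nucleophilic trisubstituted alkene. Reduction of 6 with iBu2AlH (CH2Cl2, −78 °C) should give (2E,5S)-3-methyl-5-(triethylsilyloxy)-5-[(1S)-2,6,6-trimethylcyclohex-2-en-1-yl]pent-2-en-1-ol F1, and Ac2O/pyridine should give its acetate F2. The same acid pair should then close ring B of this farnesyl acetate-type substrate to 6α-(triethylsilyloxy)drim-7-en-11-yl acetate F3. Pyridinium p-toluenesulfonate in MeOH converts this into 6α-hydroxydrim-7-en-11-yl acetate F4. K2CO3 in MeOH removes the acetate and gives diol 9, so step 5 is no longer needed.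

Step 7. Oxygen transfer to the fully substituted C9 of the hindered dienolate may be slow. Reaction at C7, addition of the enolate to the sulfonimine formed from the oxidant, or base-induced α-ketol rearrangement of the product may then compete. The fallback sets out from 10 and comes back at 12; it is a Rubottom oxidation under non-basic conditions. Et3SiOTf/Et3N (CH2Cl2, 0 °C) should silylate the C6 hydroxyl group and convert the aldehyde into the bis(triethylsilyl) dienol ether of 10 F5. Dimethyldioxirane (acetone/CH2Cl2, −78 °C) should epoxidize the electron-rich C9=C11 enol ether from the α face, and silyl migration opens the epoxide to 6α,9α-bis(triethylsilyloxy)drim-7-en-11-al F6. HF·pyridine (THF, 0 °C) then gives 12.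

Step 1. Addition of the boryl-copper species to the hindered β-carbon C6 may be slow, and mismatched double stereodifferentiation between the ligand and the C5 centre may give poor facial selectivity at C6; the base may also slowly shift the C1=C10 alkene. The fallback sets out from 1 and comes back at 3; it uses catalyst-controlled nucleophilic epoxidation followed by reductive opening. La(OiPr)3/BINOL/Ph3As=O with tBuOOH (THF, molecular sieves; BINOL enantiomer chosen for this epoxide) should give 1-[(2S,3R)-3-[(1S)-2,6,6-trimethylcyclohex-2-en-1-yl]oxiran-2-yl]ethan-1-one F7. SmI2 (THF/MeOH, −78 °C) should then cleave the C7–O bond next to the carbonyl group and give 3.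

Further compounds

F1 | step 4 | (2E,5S)-3-methyl-5-(triethylsilyloxy)-5-[(1S)-2,6,6-trimethylcyclohex-2-en-1-yl]pent-2-en-1-ol | OC/C=C(\C)C[C@H](O[Si](CC)(CC)CC)[C@@H]1C(C)=CCCC1(C)C
F2 | step 4 | (2E,5S)-3-methyl-5-(triethylsilyloxy)-5-[(1S)-2,6,6-trimethylcyclohex-2-en-1-yl]pent-2-en-1-yl acetate | CC(=O)OC/C=C(\C)C[C@H](O[Si](CC)(CC)CC)[C@@H]1C(C)=CCCC1(C)C
F3 | step 4 | (5S,6S,9S,10R)-6α-(triethylsilyloxy)drim-7-en-11-yl acetate | CC[Si](CC)(CC)O[C@H]1C=C(C)[C@H](COC(C)=O)[C@@]2(C)CCCC(C)(C)[C@H]12
F4 | step 4 | (5S,6S,9S,10R)-6α-hydroxydrim-7-en-11-yl acetate | O[C@H]1C=C(C)[C@H](COC(C)=O)[C@@]2(C)CCCC(C)(C)[C@H]12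
F5 | step 7 | bis(triethylsilyl) dienol ether of 10, (5S,6S,10S)-6α,11-bis(triethylsilyloxy)drima-7,9(11)-diene | CC[Si](CC)(CC)O[C@H]1C=C(C)C(=CO[Si](CC)(CC)CC)[C@@]2(C)CCCC(C)(C)[C@H]12
F6 | step 7 | (5S,6S,9R,10S)-6α,9α-bis(triethylsilyloxy)drim-7-en-11-al | CC[Si](CC)(CC)O[C@H]1C=C(C)[C@](O[Si](CC)(CC)CC)(C=O)[C@@]2(C)CCCC(C)(C)[C@H]12
F7 | step 1 | 1-[(2S,3R)-3-[(1S)-2,6,6-trimethylcyclohex-2-en-1-yl]oxiran-2-yl]ethan-1-one | CC(=O)[C@H]1O[C@@H]1[C@@H]2C(C)=CCCC2(C)C
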